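Ring A is built by a Dötz benzannulation that forms C5–C6, C4a–C8a and C8–C8a. Ring A is a masked hydroquinone monomethyl ether: its ring oxygen O1 on C8a faces the C6 methoxy group across the ring, the C7 methoxy group flanks C6, and C4a, which carries the C4 carbonyl, is the neighbour of C8a. One heating of pentacarbonyl[methoxy(1-methoxyvinyl)carbene]chromium with a terminal alkyne should therefore deliver the whole ring, with the free C8a phenol ready for pyranone closure. The alkyne is a racemic propargylic silyl ether that already carries C2, C3 and C4, the C2 carbonyl as a dioxolane, and the benzyl-protected guaiacylethyl arm.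

Key step: step 8

Remark on the chemistry: the silyloxy carbon of the alkyne is a stereocentre that ends as the C4 carbonyl, so every compound containing it is made and used as the racemate; the target has no stereocentre.

Step 1
Reactants: 1 dihydroferulic acid
Product: 3 3-[4-(benzyloxy)-3-methoxyphenyl]propanoic acid, via benzyl ester 2 (not isolated)
Conditions: BnBr (2.3 equiv), K2CO3, DMF, 60 °C; then NaOH, MeOH/H2O, 60 °C; HCl to pH 2
Reagents that add atoms: benzyl bromide, BrCc1ccccc1
Why: Williamson O-alkylation benzylates both the phenoxide and the carboxylate, and only the benzyl ester is then saponified because an aryl benzyl ether is inert to hydroxide.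

Step 2
Reactants: 3 3-[4-(benzyloxy)-3-methoxyphenyl]propanoic acid; 4 Meldrum's acid
Product: 6 ethyl 5-[4-(benzyloxy)-3-methoxyphenyl]-3-oxopentanoate, via acyl Meldrum's acid 5 (not isolated)
Conditions: DCC, DMAP, CH2Cl2, 0 °C to rt; filter; then EtOH, reflux
Reagents that add atoms: ethanol, CCO
Why: Carbodiimide activation C-acylates Meldrum's acid, and ethanolysis of the acyl Meldrum's acid with loss of acetone and CO2 gives the β-keto ester (Meldrum's acid homologation of a carboxylic acid), under conditions that leave the benzyl ether alone.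

Step 3
Reactants: 6 ethyl 5-[4-(benzyloxy)-3-methoxyphenyl]-3-oxopentanoate
Product: 7 ethyl (2-{2-[4-(benzyloxy)-3-methoxyphenyl]ethyl}-1,3-dioxolan-2-yl)acetate
Conditions: HOCH2CH2OH, TsOH·H2O (cat.), toluene, reflux, Dean–Stark
Reagents that add atoms: ethylene glycol, OCCO
Why: Acid-catalysed ketalisation with azeotropic removal of water converts the ketone and not the ester, and the dioxolane blocks enolisation and β-elimination at C2 in all later basic steps.

Step 4
Reactants: 7 ethyl (2-{2-[4-(benzyloxy)-3-methoxyphenyl]ethyl}-1,3-dioxolan-2-yl)acetate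
Product: 9 (2-{2-[4-(benzyloxy)-3-methoxyphenyl]ethyl}-1,3-dioxolan-2-yl)acetaldehyde, via aluminium hemiacetal 8 (not isolated)
Conditions: i-Bu2AlH (1.1 equiv), CH2Cl2, −78 °C; MeOH, then aq. potassium sodium tartrate (KNaC4H4O6)
Reagents that add atoms: none
Why: Partial ester reduction with i-Bu2AlH at low temperature stops at the aluminium hemiacetal, which the neighbouring dioxolane oxygen helps to hold until aqueous work-up releases the aldehyde.

Step 5
Reactants: 9 (2-{2-[4-(benzyloxy)-3-methoxyphenyl]ethyl}-1,3-dioxolan-2-yl)acetaldehyde; 10 ethynylmagnesium bromide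
Product: 11 racemic 1-(2-{2-[4-(benzyloxy)-3-methoxyphenyl]ethyl}-1,3-dioxolan-2-yl)but-3-yn-2-ol
Conditions: THF, −78 to 0 °C; sat. aq. NH4Cl
Reagents that add atoms: none
Why: 1,2-Addition of an alkynyl Grignard reagent to an aldehyde; the carbinol centre forms without control as the racemate, which does not matter because this carbon becomes the C4 carbonyl.

Step 6
Reactants: 11 racemic 1-(2-{2-[4-(benzyloxy)-3-methoxyphenyl]ethyl}-1,3-dioxolan-2-yl)but-3-yn-2-ol
Product: 12 racemic tert-butyl{[1-(2-{2-[4-(benzyloxy)-3-methoxyphenyl]ethyl}-1,3-dioxolan-2-yl)but-3-yn-2-yl]oxy}dimethylsilane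
Conditions: TBSCl, imidazole, DMF, rt
Reagents that add atoms: tert-butyldimethylsilyl chloride, CC(C)(C)[Si](C)(C)Cl
Why: Imidazole-promoted silylation of a secondary propargylic alcohol; the silyl ether keeps the alkyne electron-neutral, adds bulk beside the substituted alkyne carbon and stops the hydroxyl from trapping the ketene intermediate of step 8.

Step 7
Reactants: 13 methyl vinyl ether; 14 Cr(CO)6 (chromium hexacarbonyl)
Product: 17 pentacarbonyl[methoxy(1-methoxyvinyl)carbene]chromium, via 1-methoxyvinyllithium 15 (not isolated), via lithium acyl chromate 16 (not isolated)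
Conditions: t-BuLi, THF, −78 to 0 °C; Cr(CO)6, THF, −78 °C to rt; evaporate; Me3OBF4, CH2Cl2, 0 °C
Reagents that add atoms: trimethyloxonium tetrafluoroborate, C[O+](C)C.F[B-](F)(F)F
Why: Fischer carbene synthesis, in which the α-lithiated enol ether adds to a CO ligand of Cr(CO)6 and the acyl chromate is O-methylated under anhydrous conditions so that the acid-labile enol ether never meets aqueous acid; the complex is a new member of the known class of α-substituted alkenyl(methoxy)carbene complexes.

Step 8
Reactants: 17 pentacarbonyl[methoxy(1-methoxyvinyl)carbene]chromium (1.3 equiv); 12 racemic tert-butyl{[1-(2-{2-[4-(benzyloxy)-3-methoxyphenyl]ethyl}-1,3-dioxolan-2-yl)but-3-yn-2-yl]oxy}dimethylsilane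
Product: 19 racemic 2-[1-(tert-butyldimethylsilyloxy)-2-(2-{2-[4-(benzyloxy)-3-methoxyphenyl]ethyl}-1,3-dioxolan-2-yl)ethyl]-4,5-dimethoxyphenol, via arene Cr(CO)3 complex 18 (not isolated)
Conditions: THF (0.05 M, degassed), 50 °C, Ar; then air, Et2O, rt
Reagents that add atoms: none
Why: Loss of one CO ligand lets the alkyne bind and insert into the Cr=C bond to give a vinylcarbene, CO insertion gives a chromium-bound dienylketene, and ring A closes by a thermal six-electron electrocyclisation of that ketene (a formal [3+2+1] assembly) followed by tautomerisation of the cyclohexadienone to the phenol, which is first held as its Cr(CO)3 complex and is set free by air. This is the Dötz benzannulation of an α-substituted alkenyl(methoxy)carbene complex of zerovalent chromium with a terminal alkyne, known for the isopropenyl complex, for α-alkoxyalkenyl complexes made from α-lithiated cyclic enol ethers and for propargylic silyl ethers as the alkyne partner. The carbene carbon becomes C6 with its methoxy group, the vinyl carbons become C7 (with its methoxy group) and C8, one CO ligand becomes C8a and the alkyne supplies C4a and C5. No stereocentre is formed and the silyloxy carbon is not touched. The step needs the substituted alkyne carbon to end next to the CO-derived carbon, which the terminal alkyne with its branched silyloxy substituent secures on steric grounds during insertion. It also needs phenol formation to beat furan, cyclobutenone and two-alkyne pathways, which an alkenyl complex with an unhindered CH2 terminus, THF at moderate temperature and a slight excess of the carbene favour, while release by air and not by a strong oxidant keeps the hydroquinone monoether from going on to the quinone.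

Step 9
Reactants: 19 racemic 2-[1-(tert-butyldimethylsilyloxy)-2-(2-{2-[4-(benzyloxy)-3-methoxyphenyl]ethyl}-1,3-dioxolan-2-yl)ethyl]-4,5-dimethoxyphenol
Product: 20 racemic 2-[2-(2-{2-[4-(benzyloxy)-3-methoxyphenyl]ethyl}-1,3-dioxolan-2-yl)-1-hydroxyethyl]-4,5-dimethoxyphenol
Conditions: Bu4NF, AcOH (1:1), THF, rt, Ar
Reagents that add atoms: none
Why: Fluoride-mediated cleavage of the silyl ether; buffering with acetic acid keeps the electron-rich phenol protonated so that it is not oxidised as its phenoxide, and the dioxolane and the benzyl ether are inert.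

Step 10
Reactants: 20 racemic 2-[2-(2-{2-[4-(benzyloxy)-3-methoxyphenyl]ethyl}-1,3-dioxolan-2-yl)-1-hydroxyethyl]-4,5-dimethoxyphenol
Product: 21 2-(2-{2-[4-(benzyloxy)-3-methoxyphenyl]ethyl}-1,3-dioxolan-2-yl)-1-(2-hydroxy-4,5-dimethoxyphenyl)ethan-1-one
Conditions: MnO2 (activated, excess), CH2Cl2, rt
Reagents that add atoms: none
Why: Activated MnO2 oxidises benzylic alcohols selectively, and an ortho-hydroxybenzylic carbinol on an electron-rich ring is among the most reactive substrates, so the ketone, stabilised by a hydrogen bond to the phenol, should form before the ring is attacked.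

Step 11
Reactants: 21 2-(2-{2-[4-(benzyloxy)-3-methoxyphenyl]ethyl}-1,3-dioxolan-2-yl)-1-(2-hydroxy-4,5-dimethoxyphenyl)ethan-1-one
Product: 24 2-{2-[4-(benzyloxy)-3-methoxyphenyl]ethyl}-6,7-dimethoxy-4H-chromen-4-one, via 1,3-diketone 22 (not isolated), via 2-hydroxychromanone 23 (not isolated)
Conditions: conc. aq. HCl, MeOH, 60 °C
Reagents that add atoms: none
Why: Acid hydrolysis of the dioxolane frees the 1-(2-hydroxyaryl)-1,3-diketone, whose phenol adds to the C2 carbonyl, and the hemiketal loses water to give the 4-pyranone (the cyclodehydration that ends a Baker–Venkataraman chromone synthesis).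

Step 12
Reactants: 24 2-{2-[4-(benzyloxy)-3-methoxyphenyl]ethyl}-6,7-dimethoxy-4H-chromen-4-one
Product: 25 2-[2-(4-hydroxy-3-methoxyphenyl)ethyl]-6,7-dimethoxy-4H-chromen-4-one
Conditions: H2 (1 atm), 10% Pd/C, EtOAc/MeOH, rt
Reagents that add atoms: none
Why: Hydrogenolysis of the aryl benzyl ether over Pd/C at atmospheric pressure is faster than hydrogenation of the chromone C2–C3 double bond, which is a vinylogous ester, and the reaction is stopped after uptake of one equivalent of hydrogen.

Compound list
1 | dihydroferulic acid, 3-(4-hydroxy-3-methoxyphenyl)propanoic acid | OC(=O)CCc1ccc(O)c(OC)c1 | starting material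
2 | benzyl 3-[4-(benzyloxy)-3-methoxyphenyl]propanoate (formed in the flask) | O=C(OCc1ccccc1)CCc1ccc(OCc2ccccc2)c(OC)c1 | intermediate
3 | 3-[4-(benzyloxy)-3-methoxyphenyl]propanoic acid | OC(=O)CCc1ccc(OCc2ccccc2)c(OC)c1 | intermediate
4 | Meldrum's acid, 2,2-dimethyl-1,3-dioxane-4,6-dione | CC1(C)OC(=O)CC(=O)O1 | starting material
5 | 5-{3-[4-(benzyloxy)-3-methoxyphenyl]propanoyl}-2,2-dimethyl-1,3-dioxane-4,6-dione (acyl Meldrum's acid, drawn as the keto form, formed in the flask) | CC1(C)OC(=O)C(C(=O)CCc2ccc(OCc3ccccc3)c(OC)c2)C(=O)O1 | intermediate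
6 | ethyl 5-[4-(benzyloxy)-3-methoxyphenyl]-3-oxopentanoate | CCOC(=O)CC(=O)CCc1ccc(OCc2ccccc2)c(OC)c1 | intermediate
7 | ethyl (2-{2-[4-(benzyloxy)-3-methoxyphenyl]ethyl}-1,3-dioxolan-2-yl)acetate | CCOC(=O)CC1(CCc2ccc(OCc3ccccc3)c(OC)c2)OCCO1 | intermediate
8 | diisobutylaluminium hemiacetal of ester 7, [1-ethoxy-2-(2-{2-[4-(benzyloxy)-3-methoxyphenyl]ethyl}-1,3-dioxolan-2-yl)ethoxy]bis(2-methylpropyl)aluminium (formed in the flask) | CCOC(O[Al](CC(C)C)CC(C)C)CC1(CCc2ccc(OCc3ccccc3)c(OC)c2)OCCO1 | intermediate
9 | (2-{2-[4-(benzyloxy)-3-methoxyphenyl]ethyl}-1,3-dioxolan-2-yl)acetaldehyde | O=CCC1(CCc2ccc(OCc3ccccc3)c(OC)c2)OCCO1 | intermediate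
10 | ethynylmagnesium bromide, HC≡CMgBr | C#C[Mg]Br | starting material
11 | racemic 1-(2-{2-[4-(benzyloxy)-3-methoxyphenyl]ethyl}-1,3-dioxolan-2-yl)but-3-yn-2-ol | C#CC(O)CC1(CCc2ccc(OCc3ccccc3)c(OC)c2)OCCO1 | intermediate
12 | racemic tert-butyl{[1-(2-{2-[4-(benzyloxy)-3-methoxyphenyl]ethyl}-1,3-dioxolan-2-yl)but-3-yn-2-yl]oxy}dimethylsilane | C#CC(O[Si](C)(C)C(C)(C)C)CC1(CCc2ccc(OCc3ccccc3)c(OC)c2)OCCO1 | intermediate
13 | methyl vinyl ether, methoxyethene | COC=C | starting material
14 | chromium hexacarbonyl, Cr(CO)6 | O=C=[Cr](=C=O)(=C=O)(=C=O)(=C=O)=C=O | starting material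
15 | 1-methoxyvinyllithium, CH2=C(OMe)Li (formed in the flask) | [Li]C(=C)OC | intermediate
16 | lithium pentacarbonyl(2-methoxyacryloyl)chromate, Li[(CO)5CrC(O)C(OMe)=CH2] (formed in the flask) | [Li+].[O-]C(C(=C)OC)=[Cr](=C=O)(=C=O)(=C=O)(=C=O)=C=O | intermediate
17 | pentacarbonyl[methoxy(1-methoxyvinyl)carbene]chromium, (CO)5Cr=C(OMe)C(OMe)=CH2 | COC(C(=C)OC)=[Cr](=C=O)(=C=O)(=C=O)(=C=O)=C=O | intermediate
18 | Cr(CO)3 complex of phenol 19, bound η6 through ring A (formed in the flask; the η6 bond is written as a dot) | COc1cc(O)c(cc1OC)C(O[Si](C)(C)C(C)(C)C)CC1(CCc2ccc(OCc3ccccc3)c(OC)c2)OCCO1.O=C=[Cr](=C=O)=C=O | intermediate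
19 | racemic 2-[1-(tert-butyldimethylsilyloxy)-2-(2-{2-[4-(benzyloxy)-3-methoxyphenyl]ethyl}-1,3-dioxolan-2-yl)ethyl]-4,5-dimethoxyphenol | COc1cc(O)c(cc1OC)C(O[Si](C)(C)C(C)(C)C)CC1(CCc2ccc(OCc3ccccc3)c(OC)c2)OCCO1 | intermediate
20 | racemic 2-[2-(2-{2-[4-(benzyloxy)-3-methoxyphenyl]ethyl}-1,3-dioxolan-2-yl)-1-hydroxyethyl]-4,5-dimethoxyphenol | COc1cc(O)c(cc1OC)C(O)CC1(CCc2ccc(OCc3ccccc3)c(OC)c2)OCCO1 | intermediate
21 | 2-(2-{2-[4-(benzyloxy)-3-methoxyphenyl]ethyl}-1,3-dioxolan-2-yl)-1-(2-hydroxy-4,5-dimethoxyphenyl)ethan-1-one | COc1cc(O)c(cc1OC)C(=O)CC1(CCc2ccc(OCc3ccccc3)c(OC)c2)OCCO1 | intermediate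
22 | 5-[4-(benzyloxy)-3-methoxyphenyl]-1-(2-hydroxy-4,5-dimethoxyphenyl)pentane-1,3-dione (formed in the flask) | COc1cc(O)c(cc1OC)C(=O)CC(=O)CCc1ccc(OCc2ccccc2)c(OC)c1 | intermediate
23 | racemic 2-{2-[4-(benzyloxy)-3-methoxyphenyl]ethyl}-2-hydroxy-6,7-dimethoxy-2,3-dihydro-4H-chromen-4-one (formed in the flask) | COc1cc2OC(O)(CCc3ccc(OCc4ccccc4)c(OC)c3)CC(=O)c2cc1OC | intermediate
24 | 2-{2-[4-(benzyloxy)-3-methoxyphenyl]ethyl}-6,7-dimethoxy-4H-chromen-4-one | COc1cc2oc(CCc3ccc(OCc4ccccc4)c(OC)c3)cc(=O)c2cc1OC | intermediate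
25 | 2-[2-(4-hydroxy-3-methoxyphenyl)ethyl]-6,7-dimethoxy-4H-chromen-4-one | COc1cc(CCc2cc(=O)c3cc(OC)c(OC)cc3o2)ccc1O | target

Total step count: 12.
Longest linear sequence: 11 steps (steps 1 to 6 and 8 to 12); step 7 is a one-step side branch.

Steps most likely to fail

1. Step 8. The electron-rich α-methoxyvinyl complex may lose its enol ether or oligomerise faster than it takes up the alkyne, or the vinylketene may be diverted into furan or cyclobutenone formation, so that little phenol is formed. The fallback replaces the benzannulation by a classical Baker–Venkataraman chromone synthesis. It sets out from acid 3, which is esterified with commercial 1-(2-hydroxy-4,5-dimethoxyphenyl)ethan-1-one (EDC·HCl, DMAP, CH2Cl2) to give 2-acetyl-4,5-dimethoxyphenyl 3-[4-(benzyloxy)-3-methoxyphenyl]propanoate F1. KOt-Bu in THF should then move the acyl group from the phenol oxygen to the methyl ketone enolate carbon and give diketone 22, where the route is rejoined; 22 is cyclised to 24 under the conditions of step 11.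

2. Step 7. Acid released during O-methylation may hydrolyse or oligomerise the enol ether, and the complex may be lost on chromatography. The fallback forms the carbene C–OMe bond by alcoholysis of an acyloxycarbene in place of oxonium alkylation. It sets out from lithium acyl chromate 16, which is taken up in degassed water and precipitated with Me4NBr as tetramethylammonium pentacarbonyl(2-methoxyacryloyl)chromate F2, a salt that can be recrystallised and stored. Acetyl bromide in CH2Cl2 at −40 °C should convert it into pentacarbonyl[acetoxy(1-methoxyvinyl)carbene]chromium F3, and methanol at −40 to −20 °C should exchange acetoxy for methoxy. After a cold NaHCO3 wash this returns to the route at 17, which is used crude in step 8.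

3. Step 10. The hydroquinone monoether ring may be oxidised towards a quinone, or the ortho-hydroxybenzylic alcohol may dehydrate to an ortho-quinone methide, in competition with oxidation of the carbinol. The fallback masks the phenol before the oxidation. It sets out from phenol 19, which is converted with MOMCl and i-Pr2NEt in CH2Cl2 into racemic tert-butyl{1-[4,5-dimethoxy-2-(methoxymethoxy)phenyl]-2-(2-{2-[4-(benzyloxy)-3-methoxyphenyl]ethyl}-1,3-dioxolan-2-yl)ethoxy}dimethylsilane F4. Bu4NF in THF should give racemic 2-(2-{2-[4-(benzyloxy)-3-methoxyphenyl]ethyl}-1,3-dioxolan-2-yl)-1-[4,5-dimethoxy-2-(methoxymethoxy)phenyl]ethan-1-ol F5, and Dess–Martin periodinane in CH2Cl2 should oxidise it to 2-(2-{2-[4-(benzyloxy)-3-methoxyphenyl]ethyl}-1,3-dioxolan-2-yl)-1-[4,5-dimethoxy-2-(methoxymethoxy)phenyl]ethan-1-one F6. The HCl/MeOH conditions of step 11 then remove the methoxymethyl group and the dioxolane and close the pyranone, returning to the route at 24.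

Further compounds
F1 | step 8 | 2-acetyl-4,5-dimethoxyphenyl 3-[4-(benzyloxy)-3-methoxyphenyl]propanoate | CC(=O)c1cc(OC)c(OC)cc1OC(=O)CCc1ccc(OCc2ccccc2)c(OC)c1
F2 | step 7 | tetramethylammonium pentacarbonyl(2-methoxyacryloyl)chromate | C[N+](C)(C)C.[O-]C(C(=C)OC)=[Cr](=C=O)(=C=O)(=C=O)(=C=O)=C=O
F3 | step 7 | pentacarbonyl[acetoxy(1-methoxyvinyl)carbene]chromium | CC(=O)OC(C(=C)OC)=[Cr](=C=O)(=C=O)(=C=O)(=C=O)=C=O
F4 | step 10 | racemic tert-butyl{1-[4,5-dimethoxy-2-(methoxymethoxy)phenyl]-2-(2-{2-[4-(benzyloxy)-3-methoxyphenyl]ethyl}-1,3-dioxolan-2-yl)ethoxy}dimethylsilane | COCOc1cc(OC)c(OC)cc1C(O[Si](C)(C)C(C)(C)C)CC1(CCc2ccc(OCc3ccccc3)c(OC)c2)OCCO1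
F5 | step 10 | racemic 2-(2-{2-[4-(benzyloxy)-3-methoxyphenyl]ethyl}-1,3-dioxolan-2-yl)-1-[4,5-dimethoxy-2-(methoxymethoxy)phenyl]ethan-1-ol | COCOc1cc(OC)c(OC)cc1C(O)CC1(CCc2ccc(OCc3ccccc3)c(OC)c2)OCCO1
F6 | step 10 | 2-(2-{2-[4-(benzyloxy)-3-methoxyphenyl]ethyl}-1,3-dioxolan-2-yl)-1-[4,5-dimethoxy-2-(methoxymethoxy)phenyl]ethan-1-one | COCOc1cc(OC)c(OC)cc1C(=O)CC1(CCc2ccc(OCc3ccccc3)c(OC)c2)OCCO1
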